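The cyclohexene ring is numbered C1 (stereocentre), C2 (methyl-bearing alkene carbon), C3 (vinylic CH), C4 and C5 (CH2) and C6 (CMe2), and is disconnected at both ends of its C4–C5 bridge. The key step exploits the 1,4-relation between C3 and the quaternary C6. In one flask vinyllithium adds to 4-methylpent-3-enal (C3–C4), and the derived 1,5-dien-3-olate undergoes an anionic oxy-Cope shift that turns the linear prenyl terminus into the quaternary carbon (C5–C6). The resulting 4,4-dimethylhex-5-enal is closed by metathesis to an (R)-cyclohexenol. Its carbinol stereocentre is relayed to C1 by a decarboxylative Claisen rearrangement; sulfone alkylation with a geraniol-derived bromide and esterification with linoleic acid complete the route.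

Key step: step 2

Assumption: vinyllithium is used as a pre-formed THF solution.

Step 1
Reactants: 1 4-methylpent-3-en-1-ol
Product: 2 4-methylpent-3-enal
Conditions: Dess–Martin periodinane, NaHCO3, CH2Cl2, 0 °C; cold filtered solution used directly
Reagents that add atoms: none
Why: Dess–Martin oxidation of a primary alcohol, buffered and cold so that the β,γ-alkene should not move into conjugation; no stereocentre is formed.

Step 2
Reactants: 2 4-methylpent-3-enal
Product: 6 4,4-dimethylhex-5-enal, via lithium 6-methylhepta-1,5-dien-3-olate 3 (not isolated), via potassium 6-methylhepta-1,5-dien-3-olate 4 (not isolated), via potassium 4,4-dimethylhexa-1,5-dien-1-olate 5 (not isolated)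
Conditions: CH2=CHLi, THF, −78 °C; then KOt-Bu, 18-crown-6, −78 to 25 °C (same flask); pH 7 buffer, 0 °C
Reagents that add atoms: vinyllithium, [Li]C=C
Why: 1,2-Addition of the vinyl anion to the aldehyde carbon forms the C3–C4 bond and gives alkoxide 3; exchange of lithium for crown-complexed potassium gives the loose ion pair 4, which should undergo a [3,3] shift through a chair transition state in which the vinyl terminus bonds to the dimethyl-substituted alkene carbon (C5–C6) while the bond between the carbinol carbon and the allylic CH2 breaks, and enolate 5 is protonated to 6. The closest known reaction type is the tandem carbonyl 1,2-addition/anionic oxy-Cope rearrangement of 1,5-dien-3-olates. No ring is closed here; the ring is closed in step 4 by metathesis. No stereocentre survives, since the carbinol centre of 3 is racemic and is erased in 5, and C6 carries two identical methyl groups. The step needs the [3,3] shift to win over α-deprotonation of the aldehyde and over dissociative allyl transfer; fast addition at −78 °C, the single 1,5-diene array in 4 and the irreversible formation of enolate 5 should secure this. The crowded gem-dimethyl terminus is tolerated because only one σ-bond is made to it within an intramolecular six-membered array.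

Step 3
Reactants: 6 4,4-dimethylhex-5-enal
Product: 7 (3R)-2,6,6-trimethylocta-1,7-dien-3-ol
Conditions: [CH2=C(CH3)]2Zn (from CH2=C(CH3)MgBr and ZnCl2, Mg salts precipitated with 1,4-dioxane), (−)-MIB [(2S)-3-exo-morpholinoisoborneol] (5 mol %), toluene, 0 °C
Reagents that add atoms: prop-1-en-2-ylmagnesium bromide, C=C(C)[Mg]Br
Why: Amino-alcohol-catalysed enantioselective alkenylzinc addition to an aldehyde (Oppolzer–Radinov type), in which the zinc alkoxide of (−)-MIB should direct transfer of the 2-propenyl group to the Si face and so set the (3R) carbinol centre.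

Step 4
Reactants: 7 (3R)-2,6,6-trimethylocta-1,7-dien-3-ol
Product: 8 (1R)-2,4,4-trimethylcyclohex-2-en-1-ol
Conditions: second-generation Hoveyda–Grubbs catalyst (5 mol %), 1,4-benzoquinone (10 mol %), toluene (0.01 M), 80 °C
Reagents that add atoms: none
Why: Ring-closing olefin metathesis to the six-membered ring with loss of ethene, helped by the gem-dimethyl (Thorpe–Ingold) effect and the free allylic hydroxyl, with benzoquinone suppressing ruthenium hydride isomerisation; the carbinol centre is untouched.

Step 5
Reactants: 8 (1R)-2,4,4-trimethylcyclohex-2-en-1-ol; 9 2-[(4-methylphenyl)sulfonyl]acetic acid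
Product: 10 (1R)-2,4,4-trimethylcyclohex-2-en-1-yl 2-[(4-methylphenyl)sulfonyl]acetate
Conditions: DCC, DMAP (cat.), CH2Cl2, 0 to 25 °C
Reagents that add atoms: none
Why: Steglich esterification at oxygen, so the carbinol configuration is retained.

Step 6
Reactants: 10 (1R)-2,4,4-trimethylcyclohex-2-en-1-yl 2-[(4-methylphenyl)sulfonyl]acetate
Product: 13 1-methyl-4-({[(1S)-2,6,6-trimethylcyclohex-2-en-1-yl]methyl}sulfonyl)benzene, via silyl ketene acetal 11 (not isolated), via trimethylsilyl ester 12 (not isolated)
Conditions: BSA (0.2 equiv), KOAc (0.1 equiv), toluene, 110 °C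
Reagents that add atoms: none
Why: Decarboxylative Claisen rearrangement (Ireland–Claisen type followed by desilylative loss of CO2 from 12): the [3,3] shift of ketene acetal 11 is suprafacial, so the new C–C bond should form at the alkene CH next to the gem-dimethyl carbon on the ring face that carried the oxygen, moving the double bond and turning (1R) into (1S).

Step 7
Reactants: 14 geraniol [(2E)-3,7-dimethylocta-2,6-dien-1-ol]
Product: 15 tert-butyl{[(2E)-3,7-dimethylocta-2,6-dien-1-yl]oxy}dimethylsilane
Conditions: TBSCl, imidazole, CH2Cl2, 25 °C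
Reagents that add atoms: tert-butyldimethylsilyl chloride, CC(C)(C)[Si](C)(C)Cl
Why: Silyl ether protection of the primary allylic alcohol.

Step 8
Reactants: 15 tert-butyl{[(2E)-3,7-dimethylocta-2,6-dien-1-yl]oxy}dimethylsilane
Product: 16 (2E,6E)-8-{[tert-butyl(dimethyl)silyl]oxy}-2,6-dimethylocta-2,6-dien-1-ol
Conditions: SeO2 (0.1 equiv), t-BuOOH, salicylic acid (cat.), CH2Cl2, 25 °C
Reagents that add atoms: tert-butyl hydroperoxide, CC(C)(C)OO
Why: Sharpless catalytic SeO2/t-BuOOH allylic oxidation (ene reaction then [2,3] shift), which should hydroxylate the (E)-methyl of the remote, more electron-rich trisubstituted alkene and keep the (E) geometry.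

Step 9
Reactants: 16 (2E,6E)-8-{[tert-butyl(dimethyl)silyl]oxy}-2,6-dimethylocta-2,6-dien-1-ol
Product: 17 {[(2E,6E)-8-bromo-3,7-dimethylocta-2,6-dien-1-yl]oxy}(tert-butyl)dimethylsilane
Conditions: CBr4, PPh3, CH2Cl2, −20 to 0 °C
Reagents that add atoms: carbon tetrabromide, BrC(Br)(Br)Br
Why: Appel bromination, an SN2 displacement at the primary allylic carbon under neutral conditions that should keep the alkene geometry and the silyl ether.

Step 10
Reactants: 13 1-methyl-4-({[(1S)-2,6,6-trimethylcyclohex-2-en-1-yl]methyl}sulfonyl)benzene; 17 {[(2E,6E)-8-bromo-3,7-dimethylocta-2,6-dien-1-yl]oxy}(tert-butyl)dimethylsilane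
Product: 19 tert-butyl({(2E,6E)-3,7-dimethyl-9-[(4-methylphenyl)sulfonyl]-9-[(1S)-2,6,6-trimethylcyclohex-2-en-1-yl]nona-2,6-dien-1-yl}oxy)dimethylsilane (epimers at C9), via lithiated sulfone 18 (not isolated)
Conditions: n-BuLi, THF, −78 °C; then 17, −78 to −20 °C
Reagents that add atoms: none
Why: Alkylation of the α-sulfonyl carbanion 18 with a primary allylic bromide (Julia-type sulfone coupling) by SN2 attack without allylic transposition; the sulfone-bearing carbon forms as an epimer mixture that is removed in step 11, and the ring stereocentre is not deprotonated.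

Step 11
Reactants: 19 sulfone coupling product (epimers at C9)
Product: 20 tert-butyl({(2E,6E)-3,7-dimethyl-9-[(1S)-2,6,6-trimethylcyclohex-2-en-1-yl]nona-2,6-dien-1-yl}oxy)dimethylsilane
Conditions: Mg, HgCl2 (cat.), MeOH/THF, 25 °C
Reagents that add atoms: none
Why: Reductive desulfonylation by electron transfer from magnesium; the sulfone is homoallylic to both neighbouring alkenes, so no double-bond shift is expected and the silyl ether and ring stereocentre should persist.

Step 12
Reactants: 20 silyl ether
Product: 21 (2E,6E)-3,7-dimethyl-9-[(1S)-2,6,6-trimethylcyclohex-2-en-1-yl]nona-2,6-dien-1-ol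
Conditions: TBAF, THF, 0 to 25 °C
Reagents that add atoms: none
Why: Fluoride-mediated cleavage of the silyl ether.

Step 13
Reactants: 21 (2E,6E)-3,7-dimethyl-9-[(1S)-2,6,6-trimethylcyclohex-2-en-1-yl]nona-2,6-dien-1-ol; 22 linoleic acid [(9Z,12Z)-octadeca-9,12-dienoic acid]
Product: 23 (2E,6E)-3,7-dimethyl-9-[(1S)-2,6,6-trimethylcyclohex-2-en-1-yl]nona-2,6-dien-1-yl (9Z,12Z)-octadeca-9,12-dienoate (CNP0369707.1)
Conditions: DCC, DMAP (cat.), CH2Cl2, 0 to 25 °C
Reagents that add atoms: none
Why: Steglich esterification, mild and neutral, which should leave the skipped (Z,Z)-diene and the trisubstituted alkenes unchanged.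

Compound list
1 | 4-methylpent-3-en-1-ol | CC(C)=CCCO | starting material
2 | 4-methylpent-3-enal | CC(C)=CCC=O | intermediate
3 | lithium 6-methylhepta-1,5-dien-3-olate | [Li+].[O-]C(C=C)CC=C(C)C | intermediate
4 | potassium 6-methylhepta-1,5-dien-3-olate | [K+].[O-]C(C=C)CC=C(C)C | intermediate
5 | potassium 4,4-dimethylhexa-1,5-dien-1-olate | [K+].[O-]C=CCC(C)(C)C=C | intermediate
6 | 4,4-dimethylhex-5-enal | O=CCCC(C)(C)C=C | intermediate
7 | (3R)-2,6,6-trimethylocta-1,7-dien-3-ol | C=C(C)[C@H](O)CCC(C)(C)C=C | intermediate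
8 | (1R)-2,4,4-trimethylcyclohex-2-en-1-ol | O[C@H]1C(C)=CC(C)(C)CC1 | intermediate
9 | 2-[(4-methylphenyl)sulfonyl]acetic acid | Cc1ccc(cc1)S(=O)(=O)CC(=O)O | starting material
10 | (1R)-2,4,4-trimethylcyclohex-2-en-1-yl 2-[(4-methylphenyl)sulfonyl]acetate | Cc1ccc(cc1)S(=O)(=O)CC(=O)O[C@H]1C(C)=CC(C)(C)CC1 | intermediate
11 | 1-methyl-4-({2-{[(1R)-2,4,4-trimethylcyclohex-2-en-1-yl]oxy}-2-[(trimethylsilyl)oxy]ethenyl}sulfonyl)benzene (silyl ketene acetal) | Cc1ccc(cc1)S(=O)(=O)C=C(O[Si](C)(C)C)O[C@H]1C(C)=CC(C)(C)CC1 | intermediate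
12 | trimethylsilyl 2-[(4-methylphenyl)sulfonyl]-2-[(1S)-2,6,6-trimethylcyclohex-2-en-1-yl]acetate | Cc1ccc(cc1)S(=O)(=O)C([C@@H]1C(C)=CCCC1(C)C)C(=O)O[Si](C)(C)C | intermediate
13 | 1-methyl-4-({[(1S)-2,6,6-trimethylcyclohex-2-en-1-yl]methyl}sulfonyl)benzene | Cc1ccc(cc1)S(=O)(=O)C[C@@H]1C(C)=CCCC1(C)C | intermediate
14 | geraniol | CC(C)=CCC/C(C)=C/CO | starting material
15 | tert-butyl{[(2E)-3,7-dimethylocta-2,6-dien-1-yl]oxy}dimethylsilane | CC(C)=CCC/C(C)=C/CO[Si](C)(C)C(C)(C)C | intermediate
16 | (2E,6E)-8-{[tert-butyl(dimethyl)silyl]oxy}-2,6-dimethylocta-2,6-dien-1-ol | OC/C(C)=C/CC/C(C)=C/CO[Si](C)(C)C(C)(C)C | intermediate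
17 | {[(2E,6E)-8-bromo-3,7-dimethylocta-2,6-dien-1-yl]oxy}(tert-butyl)dimethylsilane | BrC/C(C)=C/CC/C(C)=C/CO[Si](C)(C)C(C)(C)C | intermediate
18 | lithium salt of 13 at the sulfonyl-bearing carbon | [Li]C([C@@H]1C(C)=CCCC1(C)C)S(=O)(=O)c1ccc(C)cc1 | intermediate
19 | tert-butyl({(2E,6E)-3,7-dimethyl-9-[(4-methylphenyl)sulfonyl]-9-[(1S)-2,6,6-trimethylcyclohex-2-en-1-yl]nona-2,6-dien-1-yl}oxy)dimethylsilane | CC(C)(C)[Si](C)(C)OC/C=C(\C)CC/C=C(\C)CC([C@@H]1C(C)=CCCC1(C)C)S(=O)(=O)c1ccc(C)cc1 | intermediate
20 | tert-butyl({(2E,6E)-3,7-dimethyl-9-[(1S)-2,6,6-trimethylcyclohex-2-en-1-yl]nona-2,6-dien-1-yl}oxy)dimethylsilane | CC(C)(C)[Si](C)(C)OC/C=C(\C)CC/C=C(\C)CC[C@@H]1C(C)=CCCC1(C)C | intermediate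
21 | (2E,6E)-3,7-dimethyl-9-[(1S)-2,6,6-trimethylcyclohex-2-en-1-yl]nona-2,6-dien-1-ol | OC/C=C(\C)CC/C=C(\C)CC[C@@H]1C(C)=CCCC1(C)C | intermediate
22 | linoleic acid | CCCCC/C=C\C/C=C\CCCCCCCC(=O)O | starting material
23 | (2E,6E)-3,7-dimethyl-9-[(1S)-2,6,6-trimethylcyclohex-2-en-1-yl]nona-2,6-dien-1-yl (9Z,12Z)-octadeca-9,12-dienoate | CCCCC/C=C\C/C=C\CCCCCCCC(=O)OC/C=C(\C)CC/C=C(\C)CC[C@@H]1C(C)=CCCC1(C)C | target

Total step count: 13. Longest linear sequence: 10 steps (steps 1–6 and 10–13).

Steps most likely to fail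

Step 2. Vinyllithium may deprotonate the β,γ-unsaturated aldehyde at its doubly activated CH2 and move the alkene into conjugation. Incomplete lithium-to-potassium exchange may also leave the alkoxide unreactive or let it drift into dissociative allyl transfer. The fallback separates the two bond formations and sets out from 2. Vinylmagnesium bromide (THF, −78 °C), which is less basic, should give isolated 6-methylhepta-1,5-dien-3-ol F1. F1 is then rearranged on its own as the preformed potassium alkoxide (KH, 18-crown-6, THF, 0 to 25 °C), and the sequence comes back to the route at 6.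

Step 3. Uncatalysed background addition promoted by residual magnesium salts may erode enantiofacial selectivity. The fallback sets the stereocentre by reduction and sets out from 6. Prop-1-en-2-ylmagnesium bromide should give racemic 2,6,6-trimethylocta-1,7-dien-3-ol F2, and Dess–Martin oxidation should give 2,6,6-trimethylocta-1,7-dien-3-one F3. Corey–Bakshi–Shibata reduction with the (S)-methyl oxazaborolidine and catecholborane at −78 °C, where the 2-propenyl group acts as the large substituent, should come back to the route at 7.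

Step 6. The sigmatropic shift must form a bond at an alkene carbon next to the quaternary carbon and may be slow enough for thermal elimination of the ester to a diene to compete. The fallback uses a [2,3] shift and sets out from 8. KH and Bu3SnCH2I should give tributyl({[(1R)-2,4,4-trimethylcyclohex-2-en-1-yl]oxy}methyl)stannane F4. Tin–lithium exchange (n-BuLi, THF, −78 °C) should trigger the suprafacial Wittig–Still rearrangement to [(1S)-2,6,6-trimethylcyclohex-2-en-1-yl]methanol F5. Di-p-tolyl disulfide and PBu3 should give 1-methyl-4-({[(1S)-2,6,6-trimethylcyclohex-2-en-1-yl]methyl}sulfanyl)benzene F6, and oxidation with H2O2 and (NH4)6Mo7O24 comes back to the route at 13.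

Further compounds
F1 | step 2 | 6-methylhepta-1,5-dien-3-ol | C=CC(O)CC=C(C)C
F2 | step 3 | 2,6,6-trimethylocta-1,7-dien-3-ol (racemic) | C=C(C)C(O)CCC(C)(C)C=C
F3 | step 3 | 2,6,6-trimethylocta-1,7-dien-3-one | C=C(C)C(=O)CCC(C)(C)C=C
F4 | step 6 | tributyl({[(1R)-2,4,4-trimethylcyclohex-2-en-1-yl]oxy}methyl)stannane | CCCC[Sn](CCCC)(CCCC)CO[C@H]1C(C)=CC(C)(C)CC1
F5 | step 6 | [(1S)-2,6,6-trimethylcyclohex-2-en-1-yl]methanol | OC[C@@H]1C(C)=CCCC1(C)C
F6 | step 6 | 1-methyl-4-({[(1S)-2,6,6-trimethylcyclohex-2-en-1-yl]methyl}sulfanyl)benzene | Cc1ccc(cc1)SC[C@@H]1C(C)=CCCC1(C)C
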